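**Plan**

- Retrosynthesis: C2–H is traced back to C2–SiMe3. Then N1–C2 and C3–Br are cut together, which opens the pyrrole ring to a 2-alkynylaniline. Last, the aryl–alkyne bond and the C–I bond that serves it are cut.
- Forward, chain: 2,4-dibromoaniline 1 is iodinated at its one free ortho position to give 2. Trimethylsilylacetylene 3 is then coupled at the C–I bond to give alkynylaniline 4; the benzene ring is bought.
- Forward, ring: CuBr2 5 closes the pyrrole ring, the only ring made, and puts bromine on C3 in the same operation, through the C3–copper species 6, to give silylindole 7. Fluoride then removes silicon to give target 8.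
- Enabling feature: the bromine on C3 sits directly beside the N1–C2 bond that the ring closure makes. On the benzene ring, C5 and C7 hold bromine and C3a holds the pyrrole carbon, so every position ortho or para to N1 is taken and CuBr2 can spend its bromine only at the alkyne.
- Stereochemistry: the target has no stereocentre and no double-bond geometry to set.

Key step: step 3

Remark: 6 is drawn as a monomeric indol-3-yl bromide of divalent copper; its real ligation and aggregation in MeCN are left open and do not change the route.

**Route**

Step 1
Reactants: 1 2,4-dibromoaniline
Product: 2 2,4-dibromo-6-iodoaniline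
Conditions: NIS (1.05 equiv), AcOH, rt, dark
Reagents that add atoms: N-iodosuccinimide, SMILES O=C1CCC(=O)N1I
Why: Electrophilic aromatic iodination; the amino group directs to its ortho and para positions, of which only C6 is still free, and the mild iodonium source should leave the amine unoxidised.

Step 2
Reactants: 2 2,4-dibromo-6-iodoaniline; 3 trimethylsilylacetylene
Product: 4 2,4-dibromo-6-[(trimethylsilyl)ethynyl]aniline
Conditions: PdCl2(PPh3)2 (2 mol%), CuI (4 mol%), Et3N, THF, rt, degassed
Reagents that add atoms: none
Why: Sonogashira coupling; zerovalent palladium inserts into the C–I bond far faster than into C–Br at room temperature, so only the iodide should be replaced, and the silyl cap prevents a second coupling at the alkyne.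

Step 3
Reactants: 4 2,4-dibromo-6-[(trimethylsilyl)ethynyl]aniline; 5 copper dibromide (CuBr2)
Product: 7 3,5,7-tribromo-2-(trimethylsilyl)-1H-indole, via indol-3-ylcopper bromide 6 (not isolated)
Conditions: CuBr2 (2.5 equiv), NaHCO3 (2 equiv), MeCN (0.05 M), rt to 50 °C, Ar
Reagents that add atoms: copper dibromide 5, SMILES Br[Cu]Br
Why: CuBr2 binds the alkyne as a π-acid and the amino nitrogen adds anti to the silyl-bearing carbon, so that N1–C2 forms in a 5-endo-dig closure of the pyrrole ring (the only ring made) and C3 is left bound to divalent copper in 6. A second equivalent of CuBr2 oxidises 6, which then gives up the C3–Br bond and CuBr, while NaHCO3 takes up the HBr that comes from the N–H proton. The closest known reaction type is the CuBr2- or CuCl2-mediated cyclisation–halogenation of 2-alkynylanilines to 3-haloindoles, which is also run on free amines with a PdBr2 cocatalyst. No stereocentre is formed. Ring closure has to outrun bromine addition across the alkyne, bromination of the benzene ring and bromodesilylation at C2: the ortho tether allows only the 5-endo mode and makes the amination intramolecular, C7, C3a and C5 are already substituted so the aniline ring offers CuBr2 no free ortho or para position, and the silyl group blocks C2 and excludes a copper acetylide. If the C3–copper bond were protonated instead, CuBr2 would be expected to brominate the resulting 2-silylindole at C3 and arrive at the same product 7.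

Step 4
Reactants: 7 3,5,7-tribromo-2-(trimethylsilyl)-1H-indole
Product: 8 3,5,7-tribromo-1H-indole
Conditions: Bu4NF (1.2 equiv), AcOH (1.5 equiv), THF, 0 °C, dark
Reagents that add atoms: none
Why: Fluoride-mediated protodesilylation; fluoride attacks silicon, the C2–Si bond of the electron-poor indole breaks and acetic acid protonates C2 at once, which keeps the medium close to neutral and should leave the C3–Br bond and the N–H untouched.

**Compound list**

1 | 2,4-dibromoaniline | Nc1ccc(Br)cc1Br | starting material
2 | 2,4-dibromo-6-iodoaniline | Nc1c(Br)cc(Br)cc1I | intermediate
3 | trimethylsilylacetylene (ethynyltrimethylsilane) | C#C[Si](C)(C)C | starting material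
4 | 2,4-dibromo-6-[(trimethylsilyl)ethynyl]aniline | C[Si](C)(C)C#Cc1cc(Br)cc(Br)c1N | intermediate
5 | copper dibromide, CuBr2 | Br[Cu]Br | starting material
6 | [5,7-dibromo-2-(trimethylsilyl)-1H-indol-3-yl]copper bromide, formed and consumed in the flask of step 3 | C[Si](C)(C)c1[nH]c2c(Br)cc(Br)cc2c1[Cu]Br | intermediate
7 | 3,5,7-tribromo-2-(trimethylsilyl)-1H-indole | C[Si](C)(C)c1[nH]c2c(Br)cc(Br)cc2c1Br | intermediate
8 | 3,5,7-tribromo-1H-indole | Brc1cc(Br)c2[nH]cc(Br)c2c1 | target

**Step count**

Total steps: 4. Longest linear sequence: 4 steps (1 → 2 → 4 → 7 → 8).

**Steps most likely to fail**

1. Step 3. The twice-brominated amine is a weak nucleophile and may close the ring too slowly, so that bromine addition across the alkyne, or bromodesilylation followed by over-bromination at C2, takes over. The fallback sets out from 4 and comes back at 8. It keeps the N1–C2 ring closure on the alkyne but separates it from the bromination. K2CO3 in MeOH at rt removes silicon from the alkyne carbon to give 2,4-dibromo-6-ethynylaniline F1. KOtBu in NMP at rt then closes the ring by base-mediated 5-endo-dig hydroamination to give 5,7-dibromo-1H-indole F2. NBS in DMF at 0 °C brominates C3, the most nucleophilic position of that indole, to give 8.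

2. Step 4. Bromine may migrate from or be lost at C3 while negative charge builds on the neighbouring C2, or the reaction may stall once fluoride has deprotonated the acidic N–H. The fallback sets out from 2 and comes back at 8. It brings in the two pyrrole carbons without silicon, so that nothing has to be removed after the C3 bromine is in place. Suzuki–Miyaura coupling of 2 at the C–I bond with (E)-2-(2-ethoxyvinyl)-4,4,5,5-tetramethyl-1,3,2-dioxaborolane (SMILES CCO/C=C/B1OC(C)(C)C(C)(C)O1; PdCl2(dppf), K2CO3, dioxane–water, 60 °C) should give 2,4-dibromo-6-[(E)-2-ethoxyethenyl]aniline F3. Warm AcOH then lets the amine add to the protonated enol ether and expels ethanol, which closes the ring to 5,7-dibromo-1H-indole F2, the same indole as in the fallback above. NBS in DMF at 0 °C completes the route to 8.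

3. Step 2. The alkyne may dimerise oxidatively at copper (Glaser coupling), and selectivity between C–I and the two C–Br bonds may erode if the coupling has to be warmed. The fallback sets out from 2 and comes back at 4. The alkynyl group is handed over from tin instead of copper, in a Stille coupling of 2 with tributyl[(trimethylsilyl)ethynyl]stannane (SMILES CCCC[Sn](CCCC)(CCCC)C#C[Si](C)(C)C; Pd(PPh3)4, toluene, 50 °C). This uses no copper, no base and no free terminal alkyne, and makes no new compound on the way.

**Further compounds**

F1 | step 3 | 2,4-dibromo-6-ethynylaniline | C#Cc1cc(Br)cc(Br)c1N
F2 | step 3 | 5,7-dibromo-1H-indole | Brc1cc(Br)c2[nH]ccc2c1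
F3 | step 4 | 2,4-dibromo-6-[(E)-2-ethoxyethenyl]aniline | CCO/C=C/c1cc(Br)cc(Br)c1N
F0 | step 2 | none | none
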